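**Fraction left.** The leftover of starting material is the number to follow. Its exposure, the natural logarithm of charged over left, grows in step with time in a pseudo-first-order reaction, and stretches at different temperatures add.

all flasks: starting material 20 mM; gas 1.7 mM (held); free catalyst 0.20 mM; added ligand 0.21 mM
- elm: impurity 37 µM; temperature 15 °C; run made earlier
- birch: impurity 77 µM; temperature 30 °C; run made earlier
- alder: impurity 150 µM; temperature 15 °C; run made earlier
- midnight: impurity 150 µM; at 40 °C throughout; time 50 h
- summer: impurity 45 µM; at 20 °C until 15 h, from then on at 40 °C; time 30 h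

- elm (time / h: product / %): 6.00: 8.0; 12.0: 14.3; 20.0: 22.4; 25.0: 24.9; 30.0: 28.6
- birch (time / h: product / %): 4.00: 18.5; 8.00: 35.9; 12.0: 49.3; 15.0: 60.2; 20.0: 70.9
- alder (time / h: product / %): 6.00: 4.4; 12.0: 11.0; 20.0: 17.2; 25.0: 19.5; 30.0: 23.5

(standard deviation of a reading: 1 percentage point)

- at the start none of reagent is dissolved
- candidate steps: reagent + free catalyst -> catalyst intermediate A; starting material + catalyst intermediate A <-> catalyst intermediate B; catalyst intermediate D -> free catalyst + product; free catalyst + added ligand <-> idle complex; catalyst intermediate B -> released group + catalyst intermediate C; catalyst intermediate C <-> catalyst intermediate D; free catalyst + impurity -> spent catalyst; gas <-> reagent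

1. the flask that ends with the higher amount of product, in percent of the starting material charged, or "neither" when 2 percentage points or less lies between them (midnight / summer / neither)
2. final product, as a percentage of the starting material charged, in midnight
3. final product, as a percentage of the starting material charged, in summer

**Living share.** One impurity takes one free catalyst. Once the impurity is used up, the surviving share is catalyst minus impurity over catalyst: 25.0% in midnight, 77.5% in summer.

**Rates.** Birch's last reading, divided by its share of 61.5%, gives 0.100 h⁻¹ at 30 °C. Elm's, with its share of 81.5%, gives 0.0138 h⁻¹ at 15 °C. Taking the same factor per degree, the rate at 40 °C is 0.377 h⁻¹, and an hour at 20 °C is worth 0.0708 of an hour at 40 °C.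

**Living hours.** Midnight counts 12.5 h and summer 12.4 h of living hours, the living share times the hours reckoned at 40 °C, so the two stand level. Exposures are then 4.71 and 4.69, which leave 0.900% and 0.919%.

**Weak link.** The share is the weak link. At the same temperature, alder's rate over elm's rate per living share reads 64.8%, above alder's final share of 25.0%. In alder, impurity therefore takes catalyst gradually; if it does so in birch, elm, midnight and summer too, the living hours read low and the rates, divided by final shares, read high, so the two errors pull against each other. The reckoning here stands at about 99.1% in each flask, with a gap inside 2 percentage points: neither.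

**The forecast.** It differs: 95% for midnight, 91% for summer, and midnight as the winner, saying “midnight is favoured because of its longer hot time”.

**The result.** Midnight ends at 98.2% and summer at 98.3%, so the answer is neither.

    reagent + free catalyst → catalyst intermediate A (k = 2260 M⁻¹ min⁻¹, Ea = 41.0 kJ mol⁻¹)
    starting material + catalyst intermediate A ⇌ catalyst intermediate B (K = 122 M⁻¹, k = 6.98 M⁻¹ min⁻¹, Ea = 58.0 kJ mol⁻¹, ΔH = −37.0 kJ mol⁻¹)
    catalyst intermediate D → free catalyst + product (k = 6.92 min⁻¹, Ea = 86.0 kJ mol⁻¹)
    free catalyst + added ligand ⇌ idle complex (K = 7210 M⁻¹, k = 189 M⁻¹ min⁻¹, Ea = 46.0 kJ mol⁻¹, ΔH = −32.0 kJ mol⁻¹)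
    catalyst intermediate B → released group + catalyst intermediate C (k = 18.8 min⁻¹, Ea = 83.0 kJ mol⁻¹)
    catalyst intermediate C ⇌ catalyst intermediate D (K = 0.321, k = 0.0561 min⁻¹, Ea = 97.0 kJ mol⁻¹, ΔH = 23.0 kJ mol⁻¹)
    free catalyst + impurity → spent catalyst (k = 739 M⁻¹ min⁻¹, Ea = 55.0 kJ mol⁻¹)
    gas ⇌ reagent, rate k8*(csat - [reagent]) (kL = 0.0696 min⁻¹)
    (constants at 20 °C)

Spent catalyst ends at 74.9% in midnight and 22.5% in summer. Their leftovers of 1.80% and 1.73% are exposures of 4.02 and 4.06, on 12.5 h and 12.4 h of living hours. A neighbour of midnight charged with 0.25 mM of impurity counts 0 h of living hours, and it ends with spent catalyst at >99.9% and product at 14.8%.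

The numbers in the tables come from a simulation with made-up constants; scatter was added.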